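**Retrosynthetic overview**

- The strategy rests on ring C: a 4-pyranone whose O1 (on C8a) and carbonyl carbon C4 (on C4a) both sit on ring A, while C2 carries ring B and C3 carries the chain C9–C10–C11 that ends in the ether oxygen on C2′.
- Last disconnection: the O(2′)–C11 ether bond of the eight-membered oxocine (ring D), giving a tertiary alcohol and a free 2′-phenol after global debenzylation.
- Key disconnection: O1–C2 and C3–C4 of ring C, giving salicylaldehyde 4 and aryl alkyl alkyne 9, joined by rhodium/copper oxidative annulation.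
- Aldehyde 4 comes from 2,4,6-trimethoxybenzaldehyde (chelation-controlled demethylation, mono-benzylation). Alkyne 9 comes from 1,3-bis(benzyloxy)benzene (iodination) and hex-5-yn-2-one (MeMgBr), joined by Sonogashira coupling.
- Ring order: rings A and B are bought, ring C is formed in step 6, ring D in step 8.

Key step: step 6

Remark on the chemistry: the target has two methylene groups (C9, C10) between C3 and the carbinol carbon C11. The alkyne partner must therefore be a 6-aryl-2-methylhex-5-yn-2-ol; a pent-4-yn-2-ol would give a chain one carbon short. Flavone numbering is used throughout. The target has no stereocentre.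

**Route**

Step 1
Reactants: 1 2,4,6-trimethoxybenzaldehyde
Product: 3 2,6-dihydroxy-4-methoxybenzaldehyde, via 2-hydroxy-4,6-dimethoxybenzaldehyde 2 (not isolated)
Conditions: AlCl3 (4 equiv), CH2Cl2, 0 °C to reflux; then cold 1 M HCl
Reagents that add atoms: none
Why: Chelation-directed Lewis acid ether cleavage; aluminium bound to the formyl oxygen activates only the methoxy groups ortho to the carbonyl through a six-membered chelate, so chloride should remove both ortho methyl groups in turn while the para methoxy group stays.

Step 2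
Reactants: 3 2,6-dihydroxy-4-methoxybenzaldehyde
Product: 4 2-(benzyloxy)-6-hydroxy-4-methoxybenzaldehyde
Conditions: BnBr (1.0 equiv), K2CO3 (1.1 equiv), acetone, rt
Reagents that add atoms: benzyl bromide, BrCc1ccccc1
Why: Williamson ether synthesis; once one hydroxyl is benzylated the other is locked in a hydrogen bond to the formyl oxygen and is a poor nucleophile, so alkylation should stop at the mono-ether.

Step 3
Reactants: 5 1,3-bis(benzyloxy)benzene
Product: 6 2,4-bis(benzyloxy)-1-iodobenzene
Conditions: NIS (1.0 equiv), TFA (10 mol%), MeCN, 0 °C to rt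
Reagents that add atoms: N-iodosuccinimide, O=C1CCC(=O)N1I
Why: Electrophilic aromatic iodination; C4 is para to one benzyloxy group and ortho to the other and is less hindered than C2, and one equivalent of NIS limits di-iodination.

Step 4
Reactants: 7 hex-5-yn-2-one
Product: 8 2-methylhex-5-yn-2-ol
Conditions: MeMgBr (1.3 equiv), THF, −78 °C to 0 °C; then cold 1 M HCl
Reagents that add atoms: methylmagnesium bromide, C[Mg]Br
Why: Grignard addition to a methyl ketone; at low temperature carbonyl addition is much faster than deprotonation of the terminal alkyne C–H.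

Step 5
Reactants: 6 2,4-bis(benzyloxy)-1-iodobenzene; 8 2-methylhex-5-yn-2-ol
Product: 9 6-[2,4-bis(benzyloxy)phenyl]-2-methylhex-5-yn-2-ol
Conditions: Pd(PPh3)2Cl2 (2 mol%), CuI (4 mol%), Et3N, THF, 40 °C
Reagents that add atoms: none
Why: Sonogashira coupling; the aryl iodide adds readily to zerovalent palladium despite the electron-rich ring, and the free tertiary alcohol is tolerated.

Step 6
Reactants: 4 2-(benzyloxy)-6-hydroxy-4-methoxybenzaldehyde; 9 6-[2,4-bis(benzyloxy)phenyl]-2-methylhex-5-yn-2-ol
Product: 10 5-(benzyloxy)-2-[2,4-bis(benzyloxy)phenyl]-3-(3-hydroxy-3-methylbutyl)-7-methoxy-4H-chromen-4-one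
Conditions: [RhCl(cod)]2 (2.5 mol%), C5H2Ph4 (1,2,3,4-tetraphenylcyclopenta-1,3-diene, 10 mol%), Cu(OAc)2·H2O (2.1 equiv), o-xylene, 130 °C, N2
Reagents that add atoms: none
Why: This is the known rhodium/copper oxidative C–H/O–H annulation of a salicylaldehyde with an internal alkyne to a 2,3-disubstituted chromone: the tetraphenylcyclopentadienyl complex of trivalent rhodium (formed by oxidation with Cu(OAc)2) binds the phenoxide of 4 and cleaves the formyl C–H with acetate assistance, giving a five-membered acyl rhodacycle. Alkyne 9 inserts into the Rh–acyl bond so that the acyl carbon (future C4) bonds to the alkyl-bearing carbon (future C3) and rhodium holds the aryl-bearing carbon (future C2), giving a seven-membered oxarhodacycle. C–O reductive elimination from this metallacycle forms the O1–C2 bond and closes ring C as a six-membered pyranone, releasing monovalent rhodium, which two equivalents of Cu(OAc)2 return to trivalent rhodium. No stereocentre is formed. The step needs regioselective insertion (ring B at C2, chain at C3); this is secured by the preference of rhodium for the aryl-substituted alkyne carbon, with the smaller CH2 terminus placed next to the acyl group. The silver-free catalyst is chosen so that no strong π-acid is present to cycloisomerise the hydroxy-alkyne, and the remote tertiary hydroxyl is expected to pass through unprotected.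

Step 7
Reactants: 10 5-(benzyloxy)-2-[2,4-bis(benzyloxy)phenyl]-3-(3-hydroxy-3-methylbutyl)-7-methoxy-4H-chromen-4-one
Product: 11 2-(2,4-dihydroxyphenyl)-5-hydroxy-3-(3-hydroxy-3-methylbutyl)-7-methoxy-4H-chromen-4-one
Conditions: H2 (1 atm), 10% Pd/C, EtOAc/MeOH, rt
Reagents that add atoms: none
Why: Catalytic hydrogenolysis of three aryl benzyl ethers; the tetrasubstituted C2=C3 bond of the chromone (a vinylogous ester) and the tertiary alcohol should not be reduced at atmospheric pressure and room temperature.

Step 8
Reactants: 11 2-(2,4-dihydroxyphenyl)-5-hydroxy-3-(3-hydroxy-3-methylbutyl)-7-methoxy-4H-chromen-4-one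
Product: 12 cyclointegrin
Conditions: TsOH·H2O (0.2 equiv), toluene/1,4-dioxane, 80 °C
Reagents that add atoms: none
Why: Acid-catalysed cyclodehydration (SN1-type etherification); protonation ionises the tertiary alcohol to the C11 cation, which the 2′-hydroxyl, held close by the C2=C3 bond, should capture to close the eight-membered oxocine. The 5-hydroxyl is chelated to the C4 carbonyl and cannot reach C11, the 4′-hydroxyl is too far away, and any alkene formed by proton loss is re-protonated to the same cation.

**Compound list**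

1 | 2,4,6-trimethoxybenzaldehyde | COc1cc(OC)c(C=O)c(OC)c1 | starting material
2 | 2-hydroxy-4,6-dimethoxybenzaldehyde | COc1cc(O)c(C=O)c(OC)c1 | intermediate (not isolated)
3 | 2,6-dihydroxy-4-methoxybenzaldehyde | COc1cc(O)c(C=O)c(O)c1 | intermediate
4 | 2-(benzyloxy)-6-hydroxy-4-methoxybenzaldehyde | COc1cc(O)c(C=O)c(OCc2ccccc2)c1 | intermediate
5 | 1,3-bis(benzyloxy)benzene | c1ccc(COc2cccc(OCc3ccccc3)c2)cc1 | starting material
6 | 2,4-bis(benzyloxy)-1-iodobenzene | Ic1ccc(OCc2ccccc2)cc1OCc1ccccc1 | intermediate
7 | hex-5-yn-2-one | CC(=O)CCC#C | starting material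
8 | 2-methylhex-5-yn-2-ol | CC(C)(O)CCC#C | intermediate
9 | 6-[2,4-bis(benzyloxy)phenyl]-2-methylhex-5-yn-2-ol | CC(C)(O)CCC#Cc1ccc(OCc2ccccc2)cc1OCc1ccccc1 | intermediate
10 | 5-(benzyloxy)-2-[2,4-bis(benzyloxy)phenyl]-3-(3-hydroxy-3-methylbutyl)-7-methoxy-4H-chromen-4-one | COc1cc(OCc2ccccc2)c2c(=O)c(CCC(C)(C)O)c(-c3ccc(OCc4ccccc4)cc3OCc3ccccc3)oc2c1 | intermediate
11 | 2-(2,4-dihydroxyphenyl)-5-hydroxy-3-(3-hydroxy-3-methylbutyl)-7-methoxy-4H-chromen-4-one | COc1cc(O)c2c(=O)c(CCC(C)(C)O)c(-c3ccc(O)cc3O)oc2c1 | intermediate
12 | cyclointegrin | COc1cc(O)c2c(=O)c3c(oc2c1)-c1ccc(O)cc1OC(C)(C)CC3 | target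

**Step count**

Total step count: 8 steps.
Longest linear sequence: 5 steps (for example steps 1, 2, 6, 7, 8).

**Steps most likely to fail**

1. Step 6 (key annulation). What may go wrong:
- the alkyne may insert in the reverse sense, placing ring B at C3;
- the acyl rhodium may lose CO before insertion;
- the hindered, electron-rich aldehyde may undergo C–H cleavage only slowly;
- the hydroxy-alkyne may cycloisomerise or dehydrate at 130 °C.

Fallback, setting out from 4 and 6 and coming back to the route at 11: ring C is built by iodocyclisation of an ynone and the side chain is attached afterwards by cross-coupling. Aldehyde 4 is benzylated (BnBr, K2CO3, DMF, 70 °C) to the symmetrical 2,6-bis(benzyloxy)-4-methoxybenzaldehyde F1. HC≡CMgBr (THF, 0 °C) should give racemic 1-[2,6-bis(benzyloxy)-4-methoxyphenyl]prop-2-yn-1-ol F2. Sonogashira coupling of F2 with iodide 6 (Pd(PPh3)2Cl2, CuI, Et3N) should give 1-[2,6-bis(benzyloxy)-4-methoxyphenyl]-3-[2,4-bis(benzyloxy)phenyl]prop-2-yn-1-ol F3, which MnO2 (CH2Cl2, rt) oxidises to 1-[2,6-bis(benzyloxy)-4-methoxyphenyl]-3-[2,4-bis(benzyloxy)phenyl]prop-2-yn-1-one F4. With ICl (CH2Cl2, −78 °C) iodine adds to the carbon next to the carbonyl, one of the two equivalent ortho benzyloxy oxygens closes 6-endo on the aryl-bearing carbon, and chloride removes the benzyl group; this should give 5-(benzyloxy)-2-[2,4-bis(benzyloxy)phenyl]-3-iodo-7-methoxy-4H-chromen-4-one F5. Sonogashira coupling of F5 with 2-methylbut-3-yn-2-ol should give 5-(benzyloxy)-2-[2,4-bis(benzyloxy)phenyl]-3-(3-hydroxy-3-methylbut-1-yn-1-yl)-7-methoxy-4H-chromen-4-one F6. Hydrogenation (H2, Pd/C) saturates the triple bond and cleaves the three benzyl ethers in one operation, giving 11.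

2. Step 8 (oxocine closure). What may go wrong:
- proton loss from the C11 cation may outrun the slow eight-membered ring closure;
- intermolecular capture may give oligomers;
- the product ether may re-ionise under the acid.

Fallback, setting out from 11 and coming back at 12: the ether bond is formed by alkoxymercuration of an alkene, which is kinetically controlled and made irreversible by reduction. Compound 11 is dehydrated under equilibrating conditions (TsOH, toluene, reflux with azeotropic removal of water) to 2-(2,4-dihydroxyphenyl)-5-hydroxy-7-methoxy-3-(3-methylbut-2-en-1-yl)-4H-chromen-4-one F7; any oxocine formed at this stage is already 12. Hg(OCOCF3)2 (THF, 0 °C) should then deliver the 2′-oxygen to the more substituted alkene carbon C11, giving the oxocine bearing a trifluoroacetoxymercurio group at C10, F8. NaBH4 in aqueous NaOH replaces mercury by hydrogen and gives 12.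

3. Step 1 (double demethylation). What may go wrong:
- cleavage may stop after the first ortho methoxy group, since the formyl oxygen can chelate only one side at a time;
- cleavage may extend to the para methoxy group under forcing conditions.

Fallback, setting out from 1 and coming back at 3: the pattern is set by alkylation and not by cleavage. Exhaustive demethylation of 1 (BBr3, 4 equiv, CH2Cl2, −78 °C to rt) gives 2,4,6-trihydroxybenzaldehyde F9 (also an article of commerce). One equivalent of Me2SO4 with K2CO3 in acetone at rt should methylate the 4-hydroxyl, the only one not flanking the formyl group and the most accessible, to give 3.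

**Further compounds**

F1 | step 6 | 2,6-bis(benzyloxy)-4-methoxybenzaldehyde | COc1cc(OCc2ccccc2)c(C=O)c(OCc2ccccc2)c1
F2 | step 6 | 1-[2,6-bis(benzyloxy)-4-methoxyphenyl]prop-2-yn-1-ol (racemic) | COc1cc(OCc2ccccc2)c(C(O)C#C)c(OCc2ccccc2)c1
F3 | step 6 | 1-[2,6-bis(benzyloxy)-4-methoxyphenyl]-3-[2,4-bis(benzyloxy)phenyl]prop-2-yn-1-ol (racemic) | COc1cc(OCc2ccccc2)c(C(O)C#Cc2ccc(OCc3ccccc3)cc2OCc2ccccc2)c(OCc2ccccc2)c1
F4 | step 6 | 1-[2,6-bis(benzyloxy)-4-methoxyphenyl]-3-[2,4-bis(benzyloxy)phenyl]prop-2-yn-1-one | COc1cc(OCc2ccccc2)c(C(=O)C#Cc2ccc(OCc3ccccc3)cc2OCc2ccccc2)c(OCc2ccccc2)c1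
F5 | step 6 | 5-(benzyloxy)-2-[2,4-bis(benzyloxy)phenyl]-3-iodo-7-methoxy-4H-chromen-4-one | COc1cc(OCc2ccccc2)c2c(=O)c(I)c(-c3ccc(OCc4ccccc4)cc3OCc3ccccc3)oc2c1
F6 | step 6 | 5-(benzyloxy)-2-[2,4-bis(benzyloxy)phenyl]-3-(3-hydroxy-3-methylbut-1-yn-1-yl)-7-methoxy-4H-chromen-4-one | COc1cc(OCc2ccccc2)c2c(=O)c(C#CC(C)(C)O)c(-c3ccc(OCc4ccccc4)cc3OCc3ccccc3)oc2c1
F7 | step 8 | 2-(2,4-dihydroxyphenyl)-5-hydroxy-7-methoxy-3-(3-methylbut-2-en-1-yl)-4H-chromen-4-one | COc1cc(O)c2c(=O)c(CC=C(C)C)c(-c3ccc(O)cc3O)oc2c1
F8 | step 8 | C10-(trifluoroacetoxymercurio) derivative of cyclointegrin (racemic) | COc1cc(O)c2c(=O)c3c(oc2c1)-c1ccc(O)cc1OC(C)(C)C(C3)[Hg]OC(=O)C(F)(F)F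
F9 | step 1 | 2,4,6-trihydroxybenzaldehyde | O=Cc1c(O)cc(O)cc1O
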